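**Retrosynthetic overview**
- Target ⇒ its isomer, a (2R,3R)-epoxy aryl ester: the last step closes the C2–O1 bond and relays the acyl group from the phenol oxygen to O-3 (new DMAP-catalysed cycloisomerisation).
- Epoxy aryl ester ⇒ chiral-ketone/KHSO5 epoxidation of the (E)-styrenyl alkene of a dienyl aryl ester; this sets both stereocentres.
- Dienyl aryl ester ⇒ chemoselective O-acylation of a dienyl resacetophenone with (Z)-2-(acetoxymethyl)but-2-enoic acid.
- Dienyl phenol ⇒ Suzuki coupling of a bromo-resacetophenone with an (E)-dienylboronate; acid ⇒ tert-butyl but-2-ynoate by syn-hydroalumination, hydroxymethylation and acetylation.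
- Ring order: the benzene ring is bought in; the oxirane is formed in step 6; the dihydrofuran ring is formed last, in step 7.

Assumption: the SMILES is read as 2S,3R (2,3-trans) with a Z side-chain alkene, and all four starting materials are taken as catalogue compounds.

**Route**

Step 1
Reactants: 1 2-methylbut-1-en-3-yne; 2 pinacolborane
Product: 3 4,4,5,5-tetramethyl-2-[(1E)-3-methylbuta-1,3-dien-1-yl]-1,3,2-dioxaborolane
Conditions: Cp2Zr(H)Cl (5 mol%), CH2Cl2, 25 °C, sealed vessel
Reagents that add atoms: none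
Why: Zirconocene-hydride-catalysed hydroboration of the terminal alkyne is syn and anti-Markovnikov, so boron ends on the terminal carbon trans to the isopropenyl group (E) and the 1,1-disubstituted alkene is left alone.

Step 2
Reactants: 3 4,4,5,5-tetramethyl-2-[(1E)-3-methylbuta-1,3-dien-1-yl]-1,3,2-dioxaborolane; 4 1-(5-bromo-2,4-dihydroxyphenyl)ethan-1-one
Product: 5 1-{2,4-dihydroxy-5-[(1E)-3-methylbuta-1,3-dien-1-yl]phenyl}ethan-1-one
Conditions: Pd(OAc)2 (3 mol%), SPhos (6 mol%), K3PO4, dioxane/H2O, 80 °C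
Reagents that add atoms: none
Why: Suzuki–Miyaura cross-coupling transfers the dienyl group with retention of the E geometry to the carbon that carried bromine, and the electron-rich biarylphosphine allows oxidative addition of the unprotected bromophenol.

Step 3
Reactants: 6 tert-butyl but-2-ynoate
Product: 9 tert-butyl (2Z)-2-[(acetyloxy)methyl]but-2-enoate, via vinylalane 7 (not isolated), via aluminium alkoxide 8 (not isolated)
Conditions: iBu2AlH, N-methylmorpholine N-oxide, THF, 0 to 25 °C; HCHO (monomeric, in THF), −20 to 0 °C; then Ac2O, pyridine, DMAP (cat.), 0 to 25 °C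
Reagents that add atoms: formaldehyde C=O; acetic anhydride CC(=O)OC(C)=O; diisobutylaluminium hydride CC(C)C[AlH]CC(C)C (its aluminium stays only in 7 and 8)
Why: Syn-hydroalumination of the ynoate (vinylalumination) puts hydride on C-3 and aluminium on C-2 from the same face so that methyl and ester are cis, the α-aluminated enoate adds to formaldehyde with retention, and the aluminium alkoxide is acetylated in the same flask to give the Z (angelate-type) alkene.

Step 4
Reactants: 9 tert-butyl (2Z)-2-[(acetyloxy)methyl]but-2-enoate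
Product: 10 (2Z)-2-[(acetyloxy)methyl]but-2-enoic acid
Conditions: CF3CO2H, CH2Cl2, 0 °C
Reagents that add atoms: none
Why: Acidolysis of the tert-butyl ester (E1 loss of isobutene) frees the acid without touching the primary acetate or the alkene geometry.

Step 5
Reactants: 5 1-{2,4-dihydroxy-5-[(1E)-3-methylbuta-1,3-dien-1-yl]phenyl}ethan-1-one; 10 (2Z)-2-[(acetyloxy)methyl]but-2-enoic acid
Product: 11 4-acetyl-5-hydroxy-2-[(1E)-3-methylbuta-1,3-dien-1-yl]phenyl (2Z)-2-[(acetyloxy)methyl]but-2-enoate
Conditions: N,N'-diisopropylcarbodiimide (1.1 equiv), DMAP (10 mol%), CH2Cl2, 0 °C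
Reagents that add atoms: none
Why: Steglich esterification acylates only the free 4-hydroxyl because the 2-hydroxyl is locked in a hydrogen bond to the acetyl group, and 0 °C with catalytic DMAP keeps the Z alkene intact.

Step 6
Reactants: 11 4-acetyl-5-hydroxy-2-[(1E)-3-methylbuta-1,3-dien-1-yl]phenyl (2Z)-2-[(acetyloxy)methyl]but-2-enoate
Product: 12 4-acetyl-5-hydroxy-2-[(2R,3R)-3-(prop-1-en-2-yl)oxiran-2-yl]phenyl (2Z)-2-[(acetyloxy)methyl]but-2-enoate
Conditions: 1,2:4,5-di-O-isopropylidene-β-D-erythro-hexo-2,3-diulopyranose (D-fructose-derived Shi ketone, 30 mol%), KHSO5 (1.4 equiv, as 2KHSO5·KHSO4·K2SO4), K2CO3, Bu4NHSO4 (cat.), MeCN–CH2(OMe)2–aq. Na2B4O7/Na2EDTA buffer, pH 9.5–10, 0 °C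
Reagents that add atoms: potassium peroxymonosulfate [K+].[O-]S(=O)(=O)OO
Why: Shi epoxidation, in which the dioxirane of the D-fructose-derived ketone attacks the trans-1,2-disubstituted styrenyl alkene through the spiro transition state from the face that gives the (R,R)-epoxide, sets both stereocentres, while the 1,1-disubstituted diene terminus and the electron-poor enoate are expected to react more slowly.

Step 7
Reactants: 12 4-acetyl-5-hydroxy-2-[(2R,3R)-3-(prop-1-en-2-yl)oxiran-2-yl]phenyl (2Z)-2-[(acetyloxy)methyl]but-2-enoate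
Product: 13 (2S,3R)-5-acetyl-6-hydroxy-2-(prop-1-en-2-yl)-2,3-dihydro-1-benzofuran-3-yl (2Z)-2-[(acetyloxy)methyl]but-2-enoate
Conditions: DMAP (20 mol%), 4 Å molecular sieves, MeCN, 40 °C
Reagents that add atoms: none
Why: Proposed new method: a DMAP-catalysed acyl-relay cycloisomerisation in which DMAP attacks the activated aryl ester to give an N-acylpyridinium aryloxide ion pair, the aryloxide opens the oxirane at its allylic carbon in a five-membered SN2 closure with inversion (forming the dihydrofuran ring and setting C-2 as S), and the C-3 alkoxide, whose configuration is untouched (R), collapses on the acylpyridinium to deliver the ester and return DMAP; the closest known reactions are DMAP-catalysed transesterification from aryl esters with aryloxide rebound and the base-mediated deacylative cyclisation of 2-(oxiran-2-yl)aryl esters to 2,3-dihydrobenzofuran-3-ols.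

**Compound list**

1 | 2-methylbut-1-en-3-yne | C=C(C)C#C | starting material
2 | pinacolborane (4,4,5,5-tetramethyl-1,3,2-dioxaborolane) | CC1(C)OBOC1(C)C | starting material
3 | 4,4,5,5-tetramethyl-2-[(1E)-3-methylbuta-1,3-dien-1-yl]-1,3,2-dioxaborolane | C=C(C)/C=C/B1OC(C)(C)C(C)(C)O1 | intermediate
4 | 1-(5-bromo-2,4-dihydroxyphenyl)ethan-1-one | CC(=O)c1cc(Br)c(O)cc1O | starting material
5 | 1-{2,4-dihydroxy-5-[(1E)-3-methylbuta-1,3-dien-1-yl]phenyl}ethan-1-one | CC(=O)c1cc(/C=C/C(C)=C)c(O)cc1O | intermediate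
6 | tert-butyl but-2-ynoate | CC#CC(=O)OC(C)(C)C | starting material
7 | tert-butyl (2E)-2-[bis(2-methylpropyl)alumanyl]but-2-enoate (vinylalane) | C/C=C(\C(=O)OC(C)(C)C)[Al](CC(C)C)CC(C)C | intermediate
8 | tert-butyl (2Z)-2-({[bis(2-methylpropyl)alumanyl]oxy}methyl)but-2-enoate (aluminium alkoxide) | C/C=C(\C(=O)OC(C)(C)C)CO[Al](CC(C)C)CC(C)C | intermediate
9 | tert-butyl (2Z)-2-[(acetyloxy)methyl]but-2-enoate | C/C=C(\C(=O)OC(C)(C)C)COC(C)=O | intermediate
10 | (2Z)-2-[(acetyloxy)methyl]but-2-enoic acid | C/C=C(\C(=O)O)COC(C)=O | intermediate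
11 | 4-acetyl-5-hydroxy-2-[(1E)-3-methylbuta-1,3-dien-1-yl]phenyl (2Z)-2-[(acetyloxy)methyl]but-2-enoate | C/C=C(\C(=O)Oc1cc(O)c(C(C)=O)cc1/C=C/C(C)=C)COC(C)=O | intermediate
12 | 4-acetyl-5-hydroxy-2-[(2R,3R)-3-(prop-1-en-2-yl)oxiran-2-yl]phenyl (2Z)-2-[(acetyloxy)methyl]but-2-enoate | C/C=C(\C(=O)Oc1cc(O)c(C(C)=O)cc1[C@H]2O[C@@H]2C(C)=C)COC(C)=O | intermediate
13 | (2S,3R)-5-acetyl-6-hydroxy-2-(prop-1-en-2-yl)-2,3-dihydro-1-benzofuran-3-yl (2Z)-2-[(acetyloxy)methyl]but-2-enoate | C=C(C)[C@@H]1Oc2cc(O)c(C(C)=O)cc2[C@H]1OC(=O)/C(=C\C)COC(C)=O | target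

**Step count and risks**

Total steps: 7. Longest linear sequence: 5 (steps 1, 2, 5, 6, 7, or steps 3, 4, 5, 6, 7).

Steps most likely to fail:

Step 7 (the new relay step). The ion-pair concentration may be too low for useful turnover. DMAP may also isomerise the Z enoate by conjugate addition, or open the oxirane itself and lead to the cis isomer. The benzylic ester para to the phenol can ionise under basic conditions. The fallback uses known chemistry, sets out from 12 and comes back at 13. Treatment of 12 with K2CO3 in MeOH at 0 °C removes the aryl acyl group, and the liberated phenoxide closes onto the oxirane to give 1-[(2S,3R)-3,6-dihydroxy-2-(prop-1-en-2-yl)-2,3-dihydro-1-benzofuran-5-yl]ethan-1-one F1. Its secondary benzylic hydroxyl is then esterified with fresh acid 10 (N,N'-diisopropylcarbodiimide, catalytic DMAP, CH2Cl2, 0 °C); the hydrogen-bonded phenol stays free, and this gives 13.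

Step 6 (epoxidation). The dioxirane may attack the 1,1-disubstituted diene terminus instead of the styrenyl alkene; I could not confirm the regioselectivity for this diene type from precedent. The activated aryl ester and the para-hydroxyphenyl oxirane are also base-sensitive. The fallback removes the second alkene during the epoxidation; it sets out from 4 (with 10 as acyl donor) and comes back at 12. Heck coupling of 4 with 2-methylbut-3-en-2-ol (Pd(OAc)2, P(o-tol)3, K2CO3, DMF, 90 °C) gives 1-{2,4-dihydroxy-5-[(1E)-3-hydroxy-3-methylbut-1-en-1-yl]phenyl}ethan-1-one F2. Acylation of its free 4-hydroxyl with 10 under the conditions of step 5 gives 4-acetyl-5-hydroxy-2-[(1E)-3-hydroxy-3-methylbut-1-en-1-yl]phenyl (2Z)-2-[(acetyloxy)methyl]but-2-enoate F3. Epoxidation with the same chiral ketone, now with a single reactive alkene, gives 4-acetyl-5-hydroxy-2-[(2R,3S)-3-(2-hydroxypropan-2-yl)oxiran-2-yl]phenyl (2Z)-2-[(acetyloxy)methyl]but-2-enoate F4. Dehydration of the tertiary alcohol with methyl N-(triethylammoniosulfonyl)carbamate (Burgess reagent, THF, 50 °C) can only take a methyl hydrogen next to the oxirane and so gives 12.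

Step 3 (one-flask acid construction). The aluminium allenolate may erode the Z geometry, the ester may be over-reduced, or the in situ acetylation may be incomplete. The fallback replaces hydroalumination by a tin-based sequence; it sets out from 6 and comes back at 9. Syn-hydrostannation of 6 (Bu3SnH, Pd(PPh3)4 cat., THF) gives tert-butyl (2E)-2-(tributylstannyl)but-2-enoate F5. Iododestannylation (I2, CH2Cl2, 0 °C) gives tert-butyl (2E)-2-iodobut-2-enoate F6 with retention. Stille hydroxymethylation (Bu3SnCH2OH, Pd(PPh3)4, dioxane, 90 °C) gives tert-butyl (2Z)-2-(hydroxymethyl)but-2-enoate F7, and acetylation (Ac2O, pyridine) gives 9.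

**Further compounds**

F1 | step 7 | 1-[(2S,3R)-3,6-dihydroxy-2-(prop-1-en-2-yl)-2,3-dihydro-1-benzofuran-5-yl]ethan-1-one | C=C(C)[C@@H]1Oc2cc(O)c(C(C)=O)cc2[C@H]1O
F2 | step 6 | 1-{2,4-dihydroxy-5-[(1E)-3-hydroxy-3-methylbut-1-en-1-yl]phenyl}ethan-1-one | CC(=O)c1cc(/C=C/C(C)(C)O)c(O)cc1O
F3 | step 6 | 4-acetyl-5-hydroxy-2-[(1E)-3-hydroxy-3-methylbut-1-en-1-yl]phenyl (2Z)-2-[(acetyloxy)methyl]but-2-enoate | C/C=C(\C(=O)Oc1cc(O)c(C(C)=O)cc1/C=C/C(C)(C)O)COC(C)=O
F4 | step 6 | 4-acetyl-5-hydroxy-2-[(2R,3S)-3-(2-hydroxypropan-2-yl)oxiran-2-yl]phenyl (2Z)-2-[(acetyloxy)methyl]but-2-enoate | C/C=C(\C(=O)Oc1cc(O)c(C(C)=O)cc1[C@H]2O[C@@H]2C(C)(C)O)COC(C)=O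
F5 | step 3 | tert-butyl (2E)-2-(tributylstannyl)but-2-enoate | C/C=C(\C(=O)OC(C)(C)C)[Sn](CCCC)(CCCC)CCCC
F6 | step 3 | tert-butyl (2E)-2-iodobut-2-enoate | C/C=C(\C(=O)OC(C)(C)C)I
F7 | step 3 | tert-butyl (2Z)-2-(hydroxymethyl)but-2-enoate | C/C=C(\C(=O)OC(C)(C)C)CO
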